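**Retrosynthetic overview**
1. The target is a 3-bromolabdane in which one oxygen bridges C8 and C15 (oxocane: C8, O, C15, C14, C13, C12, C11, C9) and a second oxygen spans C13/C14 (oxirane cis-fused to the oxocane).
2. Enabling feature: the oxocane oxygen sits on C15, next to the oxirane carbon C14. The oxocane/oxirane pair is therefore the Payne-type isomer of an oxepane-fused epoxonium ion (O+ on C8, C14 and C15) that carries an O-nucleophile on C13.
3. Opening that ion at C14 by O13 enlarges the oxepane to the oxocane and makes the 13,14-oxirane; the ion itself forms when the C8 cation of a bromonium-triggered chair–chair bicyclization is caught by a terminal epoxide.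
4. The open-chain epoxy silyl ether 9 comes from commercial geranylgeraniol: Sharpless epoxidation, Payne rearrangement–hydrolysis to the 1,2,3-triol, then re-closure of the oxirane on C14–C15 with a second inversion at C14.
5. Ring order: ring A, ring B, oxepane (transient), then oxocane and oxirane together, all in step 7.

Key step: step 7

Numbering: acyclic compounds use the hexadecane chain (C1 = oxygenated end); cyclized species and the target use labdane numbering (chain C1, C2, C3, C6, C7, C14, C15 become C15, C14, C13, C9, C8, C3, C4).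

Remark: which antipode of the chiral Lewis base in step 7 brominates the Re face of the terminal alkene cannot be predicted for this substrate; the route names the face and uses whichever antipode delivers it.

**Step 1**
Reactants: 1 (2E,6E,10E)-geranylgeraniol
Product: 2 (2S,3S)-2,3-epoxygeranylgeraniol
Conditions: Ti(OiPr)4 (5 mol %), L-(+)-diethyl tartrate (6 mol %), t-BuOOH, 4 Å MS, CH2Cl2, −20 °C
Reagents that add atoms: tert-butyl hydroperoxide, CC(C)(C)OO
Why: Sharpless asymmetric epoxidation is confined to the allylic 2,3-alkene and, with the L-(+)-tartrate, should deliver oxygen to the face that gives the (2S,3S)-epoxide as it does for geraniol, which sets the later C13 for good and the later C14 provisionally.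

**Step 2**
Reactants: 2 (2S,3S)-2,3-epoxygeranylgeraniol
Product: 4 (2R,3S,6E,10E)-3,7,11,15-tetramethylhexadeca-6,10,14-triene-1,2,3-triol, via Payne-isomeric terminal epoxide 3 (not isolated)
Conditions: NaOH (0.5 M aq.), t-BuOH, 75 °C
Reagents that add atoms: water, O
Why: Payne rearrangement–opening: the C1 alkoxide opens the oxirane at C2 with inversion to the terminal epoxide 3, which hydroxide opens at its primary carbon far faster than it attacks 2, so that C3 is kept and C2 inverted (direct hydroxide attack at C2 of 2 would converge on the same triol).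

**Step 3**
Reactants: 4 the (2R,3S)-triol
Product: 5 (2R,3S,6E,10E)-2,3-dihydroxy-3,7,11,15-tetramethylhexadeca-6,10,14-trien-1-yl acetate
Conditions: AcCl (1.05 equiv), 2,4,6-collidine, CH2Cl2, −78 °C
Reagents that add atoms: acetyl chloride, CC(Cl)=O
Why: Low-temperature acylation with a hindered pyridine base discriminates the primary hydroxyl from the secondary and tertiary ones (selective primary O-acetylation), and no stereocenter is touched.

**Step 4**
Reactants: 5 the primary acetate
Product: 6 (2R,3S,6E,10E)-3-hydroxy-2-[(methanesulfonyl)oxy]-3,7,11,15-tetramethylhexadeca-6,10,14-trien-1-yl acetate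
Conditions: MsCl, Et3N, CH2Cl2, −20 °C
Reagents that add atoms: methanesulfonyl chloride, CS(Cl)(=O)=O
Why: O-Sulfonylation of the only secondary hydroxyl, the tertiary one being inert at this temperature, turns O2 into a leaving group with retention because only the O–S bond is made.

**Step 5**
Reactants: 6 the hydroxy mesylate acetate
Product: 7 (2R,3S,6E,10E)-3-[(tert-butyldimethylsilyl)oxy]-2-[(methanesulfonyl)oxy]-3,7,11,15-tetramethylhexadeca-6,10,14-trien-1-yl acetate
Conditions: TBSOTf, 2,6-lutidine, CH2Cl2, −78 to 0 °C
Reagents that add atoms: tert-butyldimethylsilyl trifluoromethanesulfonate, CC(C)(C)[Si](C)(C)OS(=O)(=O)C(F)(F)F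
Why: Silyl triflate silylation is the standard way to cap a hindered tertiary alcohol and, as no alkoxide is formed, the neighbouring mesylate is not displaced and the acetate does not migrate.

**Step 6**
Reactants: 7 the silyl ether mesylate acetate
Product: 9 tert-butyl(dimethyl){[(2S,5E,9E)-6,10,14-trimethyl-2-[(2S)-oxiran-2-yl]pentadeca-5,9,13-trien-2-yl]oxy}silane, via hydroxy mesylate 8 (not isolated)
Conditions: K2CO3, MeOH, 0 °C to rt
Reagents that add atoms: none
Why: Methanolysis of the acetate frees the C1 alkoxide of 8, which displaces the adjacent mesylate in a 3-exo-tet Williamson-type epoxide closure with inversion at C2 (2R to 2S), while the silyl ether prevents any Payne equilibration.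

**Step 7**
Reactants: 9 the (S,S)-epoxy silyl ether
Product: 14 (3R,5S,8S,9S,10R,13S,14R)-3-bromo-8,15:13,14-diepoxylabdane (CNP0311742.1; trans-decalin, equatorial 3-Br, oxocane oxygen from C8 to C15, cis-fused 13,14-oxirane), via terminal bromonium ion 10 (not isolated), via bicyclic C8 carbocation 11 (not isolated), via oxepane-fused epoxonium ion 12 (not isolated), via O-silyl oxiranium ion 13 (not isolated)
Conditions: NBS (1.1 equiv), 3,3'-bis(2,4,6-triisopropylphenyl)-1,1'-binaphthalene-2,2'-diyl N-phenylphosphoramidothioate (10 mol %; single antipode, chosen for the 3R bromide), 2,6-di-tert-butyl-4-methylpyridine (0.2 equiv), 4 Å MS, CH2Cl2–toluene, −78 to −40 °C; aq. NaHCO3/Na2S2O3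
Reagents that add atoms: N-bromosuccinimide, O=C1CCC(=O)N1Br
Why: Proposed new method: the chiral Lewis base hands Br+ from NBS to the Re face of the terminal alkene (chain C14=C15) of 9; the bromonium ion 10 is opened at its tertiary carbon by the 10,11-alkene and the resulting cation by the 6,7-alkene through a chair–chair array (two 6-endo closures, anti addition across both E-alkenes) to the tertiary C8 cation 11, whose equatorial lobe is captured by the oxirane oxygen in a seven-membered (oxepane) closure to give the fused epoxonium ion 12, and the silyl ether oxygen on C13, which can stand anti to the C14–O+ bond, then attacks the ring-fusion carbon C14 (3-exo-tet, inversion), so that the bond shared by the oxepane and the oxiranium ring breaks, the seven-membered ring becomes the oxocane, the 13,14-oxirane forms (13) and the silyl cation passes to succinimide. The closest known reaction types are the Lewis-base-catalysed enantioselective bromonium polyene cyclization and the endo-selective opening of fused epoxonium ions in polyepoxide cascades, where a six-membered ring grows into an oxepane in the same manner; untested are an epoxide as terminator of a carbocyclization and an epoxide-forming, Payne-type opening of the epoxonium ion. C3 is set by the catalyst-controlled face of bromination, C5 and C10 by the chair–chair folding of the E,E-triene, C9 and C8 by anti addition across the 6E-alkene with equatorial C8–O bonding, C13 is carried over from 9 and C14 is inverted stereospecifically. The step needs capture of C8 by the epoxide and not by O13, which the bulky silyl group on the tertiary O13 secures by blocking the otherwise favoured six-ring ether closure, and opening of 12 at C14 and not at C15, which the tether secures because O13 can reach C14 in a 3-exo mode but C15 only in a 4-exo mode. Since C13 and C14 of 9 are enantiopure, bromination on the wrong face would end in a separable diastereomer of 14 and not in its enantiomer.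

**Compound list**
1 | (2E,6E,10E)-3,7,11,15-tetramethylhexadeca-2,6,10,14-tetraen-1-ol (geranylgeraniol) | CC(C)=CCC/C(C)=C/CC/C(C)=C/CC/C(C)=C/CO | starting material
2 | [(2S,3S)-3-methyl-3-[(3E,7E)-4,8,12-trimethyltrideca-3,7,11-trien-1-yl]oxiran-2-yl]methanol | CC(C)=CCC/C(C)=C/CC/C(C)=C/CC[C@]1(C)O[C@H]1CO | intermediate
3 | (2S,5E,9E)-6,10,14-trimethyl-2-[(2R)-oxiran-2-yl]pentadeca-5,9,13-trien-2-ol | CC(C)=CCC/C(C)=C/CC/C(C)=C/CC[C@](C)(O)[C@H]1CO1 | intermediate (not isolated)
4 | (2R,3S,6E,10E)-3,7,11,15-tetramethylhexadeca-6,10,14-triene-1,2,3-triol | CC(C)=CCC/C(C)=C/CC/C(C)=C/CC[C@](C)(O)[C@H](O)CO | intermediate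
5 | (2R,3S,6E,10E)-2,3-dihydroxy-3,7,11,15-tetramethylhexadeca-6,10,14-trien-1-yl acetate | CC(C)=CCC/C(C)=C/CC/C(C)=C/CC[C@](C)(O)[C@H](O)COC(C)=O | intermediate
6 | (2R,3S,6E,10E)-3-hydroxy-2-[(methanesulfonyl)oxy]-3,7,11,15-tetramethylhexadeca-6,10,14-trien-1-yl acetate | CC(C)=CCC/C(C)=C/CC/C(C)=C/CC[C@](C)(O)[C@H](OS(C)(=O)=O)COC(C)=O | intermediate
7 | (2R,3S,6E,10E)-3-[(tert-butyldimethylsilyl)oxy]-2-[(methanesulfonyl)oxy]-3,7,11,15-tetramethylhexadeca-6,10,14-trien-1-yl acetate | CC(C)=CCC/C(C)=C/CC/C(C)=C/CC[C@](C)(O[Si](C)(C)C(C)(C)C)[C@H](OS(C)(=O)=O)COC(C)=O | intermediate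
8 | (2R,3S,6E,10E)-3-[(tert-butyldimethylsilyl)oxy]-1-hydroxy-3,7,11,15-tetramethylhexadeca-6,10,14-trien-2-yl methanesulfonate | CC(C)=CCC/C(C)=C/CC/C(C)=C/CC[C@](C)(O[Si](C)(C)C(C)(C)C)[C@H](OS(C)(=O)=O)CO | intermediate (not isolated)
9 | tert-butyl(dimethyl){[(2S,5E,9E)-6,10,14-trimethyl-2-[(2S)-oxiran-2-yl]pentadeca-5,9,13-trien-2-yl]oxy}silane | CC(C)=CCC/C(C)=C/CC/C(C)=C/CC[C@](C)(O[Si](C)(C)C(C)(C)C)[C@@H]1CO1 | intermediate
10 | (R)-configured bromonium ion on the terminal alkene of 9 | CC1(C)[Br+][C@@H]1CC/C(C)=C/CC/C(C)=C/CC[C@](C)(O[Si](C)(C)C(C)(C)C)[C@@H]1CO1 | intermediate (not isolated)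
11 | 3-bromo-trans-decalin C8 carbocation (labdan-8-ylium ion) carrying the 13-silyloxy-14,15-oxirane side chain on C9 | CC1(C)[C@H](Br)CC[C@]2(C)[C@@H]1CC[C+](C)[C@H]2CC[C@](C)(O[Si](C)(C)C(C)(C)C)[C@@H]1CO1 | intermediate (not isolated)
12 | oxepane-fused epoxonium ion (8-oxoniabicyclo[5.1.0]octane unit, O+ bonded to C8, C14 and C15; 13-silyloxy) | CC1(C)[C@H](Br)CC[C@]2(C)[C@@H]1CC[C@]1(C)[O+]3C[C@H]3[C@@](C)(O[Si](C)(C)C(C)(C)C)CC[C@@H]21 | intermediate (not isolated)
13 | O-(tert-butyldimethylsilyl) oxiranium ion of 14 | CC1(C)[C@H](Br)CC[C@]2(C)[C@@H]1CC[C@]1(C)OC[C@H]3[O+]([Si](C)(C)C(C)(C)C)[C@@]3(C)CC[C@@H]21 | intermediate (not isolated)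
14 | (3R,5S,8S,9S,10R,13S,14R)-3-bromo-8,15:13,14-diepoxylabdane (CNP0311742.1) | CC1(C)[C@H](Br)CC[C@]2(C)[C@@H]1CC[C@]1(C)OC[C@H]3O[C@@]3(C)CC[C@@H]21 | target

**Total step count:** 7
**Longest linear sequence:** 7

**Steps most likely to fail**

1. Step 7 (proposed new method). Possible failures are:
   - bromination on the wrong face, or bromonium transfer between alkenes;
   - loss of a proton from the C8 cation, or its capture by O13 with loss of the silyl group, in place of capture by the oxirane;
   - opening of the epoxonium ion at C15 by an external nucleophile.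

   Fallback, with known reaction types only, sets out from 7 and returns at 14. In 7 no oxygen can reach C8, so a conventional brominative polyene cyclization with capture of the C8 cation by water (2,4,4,6-tetrabromocyclohexa-2,5-dienone, wet nitromethane) should give the 3-bromo-8-hydroxy decalin F1, separated by chromatography from the diastereomer with the antipodal decalin. K2CO3/MeOH should then close the terminal epoxide F2, and tetrabutylammonium fluoride should free O13 to give the epoxy alcohol F3. Aqueous NaOH should carry the Payne rearrangement downhill to the trisubstituted cis-13,14-epoxy-15-ol F4. Tosylation should give the epoxy tosylate F5, and an intramolecular Williamson closure of the C8 alkoxide onto C15 (KH, THF, high dilution) should give 14 with the eight-membered ring made directly.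

2. Step 6. Possible failures are migration of the silyl group from O13 to the freed C1 alkoxide, or slow displacement at C2 beside the silylated quaternary carbon. The fallback sets out from 6 and returns at 9, closing the ring before any silyl group is present. K2CO3/MeOH at 0 °C should give the (S,S)-epoxy alcohol F6, and TBSOTf/2,6-lutidine at −78 °C should then silylate the tertiary hydroxyl to 9.

3. Step 2. Possible failures are a slow two-phase hydrolysis and intermolecular opening of the terminal epoxide by alkoxides (oligomers). The fallback sets out from 1 and returns at 4, inverting C3 instead of C2. Sharpless epoxidation with D-(−)-diethyl tartrate should give the (2R,3R)-epoxy alcohol F7. Acid-catalysed hydrolysis (HClO4 cat., THF–H2O, 0 °C) should then open it at the tertiary C3 with inversion to the same triol 4.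

**Further compounds**
F1 | step 7 | (3R,5S,8S,9S,10R,13S,14R)-3-bromo-13-[(tert-butyldimethylsilyl)oxy]-8-hydroxy-14-[(methanesulfonyl)oxy]labdan-15-yl acetate | CC1(C)[C@H](Br)CC[C@]2(C)[C@@H]1CC[C@](C)(O)[C@H]2CC[C@](C)(O[Si](C)(C)C(C)(C)C)[C@H](OS(C)(=O)=O)COC(C)=O
F2 | step 7 | (3R,5S,8S,9S,10R,13S,14S)-3-bromo-13-[(tert-butyldimethylsilyl)oxy]-14,15-epoxylabdan-8-ol | CC1(C)[C@H](Br)CC[C@]2(C)[C@@H]1CC[C@](C)(O)[C@H]2CC[C@](C)(O[Si](C)(C)C(C)(C)C)[C@@H]1CO1
F3 | step 7 | (3R,5S,8S,9S,10R,13S,14S)-3-bromo-14,15-epoxylabdane-8,13-diol | CC1(C)[C@H](Br)CC[C@]2(C)[C@@H]1CC[C@](C)(O)[C@H]2CC[C@](C)(O)[C@@H]1CO1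
F4 | step 7 | (3R,5S,8S,9S,10R,13S,14R)-3-bromo-13,14-epoxylabdane-8,15-diol (cis-oxirane) | CC1(C)[C@H](Br)CC[C@]2(C)[C@@H]1CC[C@](C)(O)[C@H]2CC[C@]1(C)O[C@@H]1CO
F5 | step 7 | (3R,5S,8S,9S,10R,13S,14R)-3-bromo-13,14-epoxy-8-hydroxylabdan-15-yl 4-methylbenzenesulfonate | CC1(C)[C@H](Br)CC[C@]2(C)[C@@H]1CC[C@](C)(O)[C@H]2CC[C@]1(C)O[C@@H]1COS(=O)(=O)c1ccc(C)cc1
F6 | step 6 | (2S,5E,9E)-6,10,14-trimethyl-2-[(2S)-oxiran-2-yl]pentadeca-5,9,13-trien-2-ol | CC(C)=CCC/C(C)=C/CC/C(C)=C/CC[C@](C)(O)[C@@H]1CO1
F7 | step 2 | [(2R,3R)-3-methyl-3-[(3E,7E)-4,8,12-trimethyltrideca-3,7,11-trien-1-yl]oxiran-2-yl]methanol | CC(C)=CCC/C(C)=C/CC/C(C)=C/CC[C@@]1(C)O[C@@H]1CO
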